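The coupling partner is the reagent I count in this flask: each turnover of substrate spends one, and the by-product released can hold another as idle adduct.

substrate 0.10 M; coupling partner 0.130 M; capture agent 5.00 mM; time 2.5 h

    substrate + coupling partner → open intermediate + by-product (k1 = 0.80 M⁻¹ min⁻¹)
    open intermediate → product (k2 = 0.23 min⁻¹)
    coupling partner + by-product ⇌ idle adduct, settled at all times (K3 = 660 M⁻¹)
    open intermediate + capture agent → trapped intermediate (k4 = 0.092 M⁻¹ min⁻¹)
    coupling partner → decomposed reagent (k5 = 0.027 min⁻¹)

- part of the substrate that has reacted at 2.5 h
- share of the unused coupling partner that is free and not bound as idle adduct, at 2.5 h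

Steps 1 and 5 both draw on free coupling partner, so its concentration cancels from their ratio, whatever step 3 does. I call k5/k1 the toll, 33.7 mM: [decomposed reagent] = toll × ln(substrate charge/[substrate]). The capture agent does not enter this count.

I draw the curve of turned substrate, x, in this flask. It starts with slope 10.4 mM min⁻¹. K3 times the starting partner is 86, so by-product binds as it forms, and the fall of free partner flattens at a knee where the partner charge equals 2 times x plus the toll's share. Two passes put that knee at 0.0542 M.

Beyond the knee, partner comes from the adduct. The next landmark is the crossing, where free by-product equals adduct and [free partner] is 1/K3, 1.52 mM. The partner charge then equals 3 times x over 2 plus the toll's share, which gives x = 0.0630 M. If I guess 3.03 mM as the mean free partner, decomposition needs 1.48 h from knee to crossing, so I take the crossing as the state at the asked time: c = 63.0% and fr = 4.59%. The curve's ceiling, with the adduct emptied, lies near 79.7%.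

The forecast gives 64% and 4.3%, on the ground that “by-product binds it almost stoichiometrically”.

The flask gives 63.8% and 4.36%. At 2.50 h, free coupling partner, the limiting reagent at 1.07% of its charge, has a half-life of 0.40 h through step 1, close to the 0.43 h through step 5 read at 0.0947 h. The toll turns this flask's 0.0343 M of decomposed reagent into 36.1% substrate left, where 36.2% stands, and the neighbour flask charged with 0.40 M of substrate, holding 0.00980 M, into 74.8%, where 74.8% stands.

(The numbers of this flask were set for the occasion; the run is a simulation.)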